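**Retrosynthetic overview**

1. Ocophyllal B (benzofuran: ring A benzo, ring B furan, ring C 3,4,5-trimethoxyphenyl) ⇒ DDQ aromatisation of ring B of a trans-2,3-dihydrobenzofuran-5-carbaldehyde ⇒ C5–CHO from cleavage of an (E)-propenyl group, ring-C 4-OMe from a phenol.
2. Key disconnection: the C3–C3a and O1–C2 bonds of ring B, made together by oxidative 8-5' cross-coupling of (E)-isoeugenol (ring A, O1, C7–OMe, C5 side chain) with (E)-4-propenylsyringol (ring C, C2, C3, C3–CH3).
3. Feature used: C2–aryl, C3–CH3, O1, C7–OMe and a carbon substituent at C5 para to O1 form the 8-5' neolignan pattern of two arylpropene units; the formyl carbon is the benzylic carbon of a propenyl chain that has lost two carbons.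
4. Ring order: rings A and C come with the two phenols; ring B is the only ring built (key step, as the dihydrofuran) and is aromatised last; 4-propenylsyringol comes from 4-allyl-2,6-dimethoxyphenol by double-bond migration.

Key step: step 2

Remark: the target has no stereocentre; the dihydrobenzofurans 6–9 are racemic trans compounds drawn as the (2R,3R) enantiomer, and step 5 removes both stereocentres. (E)-Isoeugenol is taken as the commercial single isomer.

**Step 1**
Reactants: 1 4-allyl-2,6-dimethoxyphenol
Product: 2 (E)-2,6-dimethoxy-4-(prop-1-enyl)phenol
Conditions: RuClH(CO)(PPh3)3 (1 mol %), toluene, 80 °C, N2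
Reagents that add atoms: none
Why: Ruthenium hydride-catalysed alkene isomerisation (hydrometalation/β-hydride elimination) should move the terminal double bond into conjugation with the arene, the conjugated (E)-alkene being the thermodynamic product and the free phenol being tolerated as in the eugenol-to-isoeugenol conversion.

**Step 2**
Reactants: 2 (E)-2,6-dimethoxy-4-(prop-1-enyl)phenol; 3 (E)-isoeugenol
Product: 6 rac-(2R,3R)-4-[7-methoxy-3-methyl-5-((E)-prop-1-enyl)-2,3-dihydrobenzofuran-2-yl]-2,6-dimethoxyphenol, via dienone quinone methide 4 (not isolated), via phenol quinone methide 5 (not isolated)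
Conditions: Ag2O (1.5 equiv), 3 (3 equiv), toluene/acetone 2:1, rt, N2, dark; 2 (1 equiv) added over 4 h
Reagents that add atoms: none
Why: Ag2O removes one electron and one proton from each phenol; the phenoxyl radical of 2 has spin at C8 of its side chain and, with both ring positions ortho to oxygen occupied by methoxy groups, can form a C–C bond only there, while the radical of 3 offers its free ring carbon C5, so radical–radical combination makes the C3–C3a bond (benzofuran numbering) and gives dienone 4, which tautomerises on the isoeugenol half to phenol 5. Ring B then closes by 5-exo-trig conjugate (oxa-Michael) addition of the ring-A phenol oxygen to the exocyclic quinone methide carbon (O1–C2), which re-aromatises ring C as the free phenol. The closest known reaction is the Ag2O- or peroxidase-mediated 8-5' dehydrodimerisation of isoeugenol to its dihydrobenzofuran dimer, run here as a cross-coupling. C3 forms in the radical combination without facial bias and is racemic; C2 is set in the ring closure under control of C3, the aryl group taking the face anti to the C3 methyl group, so the trans isomer, which is also the more stable one, should dominate. The step needs cross- over homo-coupling and the 8-5' over the 8-O-4' and 8-8' modes: the blocked syringyl ring excludes the inverse 8-5' pairing and any syringyl 8-5' homodimer, and adding the more easily oxidised 2 slowly to an excess of 3 keeps encounters between two syringyl radicals rare. The 8-5' homodimer of 3 and oxygen-linked dimers are expected companions that must be removed by chromatography, and the oxidant is kept limiting because the phenol of 6 can itself be oxidised.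

**Step 3**
Reactants: 6 rac-(2R,3R)-4-[7-methoxy-3-methyl-5-((E)-prop-1-enyl)-2,3-dihydrobenzofuran-2-yl]-2,6-dimethoxyphenol
Product: 7 rac-(2R,3R)-7-methoxy-3-methyl-5-[(E)-prop-1-enyl]-2-(3,4,5-trimethoxyphenyl)-2,3-dihydrobenzofuran
Conditions: MeI, K2CO3, acetone, reflux
Reagents that add atoms: iodomethane (MeI), CI
Why: Williamson ether synthesis, in which the phenoxide is methylated by SN2 attack on MeI while the alkene, the cyclic benzyl aryl ether and both stereocentres are inert; capping the phenol also blocks reopening of ring B through a quinone methide and keeps a free phenol away from DDQ later.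

**Step 4**
Reactants: 7 rac-(2R,3R)-7-methoxy-3-methyl-5-[(E)-prop-1-enyl]-2-(3,4,5-trimethoxyphenyl)-2,3-dihydrobenzofuran
Product: 9 rac-(2R,3R)-7-methoxy-3-methyl-2-(3,4,5-trimethoxyphenyl)-2,3-dihydrobenzofuran-5-carbaldehyde, via glycol 8 (not isolated)
Conditions: OsO4 (2 mol %), NaIO4 (4 equiv), 2,6-lutidine (2 equiv), 1,4-dioxane/H2O 3:1, rt
Reagents that add atoms: osmium tetroxide, O=[Os](=O)(=O)=O (transfers the oxygen); sodium periodate, [Na+].[O-]I(=O)(=O)=O (terminal oxygen source)
Why: Lemieux–Johnson oxidation, in which osmylation of the only C=C bond gives glycol 8 and periodate cleaves it to the aryl aldehyde and acetaldehyde, with 2,6-lutidine suppressing ketol formation and C2 and C3 untouched; the cleavage is placed before the aromatisation so that osmium never meets a benzofuran C2=C3 bond and DDQ never meets an electron-rich propenylarene, whose allylic methyl group is open to hydride abstraction.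

**Step 5**
Reactants: 9 rac-(2R,3R)-7-methoxy-3-methyl-2-(3,4,5-trimethoxyphenyl)-2,3-dihydrobenzofuran-5-carbaldehyde
Product: 10 ocophyllal B, 7-methoxy-3-methyl-2-(3,4,5-trimethoxyphenyl)benzofuran-5-carbaldehyde
Conditions: DDQ (1.5 equiv), 1,4-dioxane (dry), reflux
Reagents that add atoms: none
Why: DDQ dehydrogenation, in which hydride abstraction from C2–H (benzylic to ring C and α to O1) followed by loss of the C3 proton is driven by the gain of benzofuran aromaticity, as in the known conversion of 2-aryl-2,3-dihydrobenzofuran neolignans into 2-arylbenzofurans; the aldehyde and aryl methyl ethers are inert and both stereocentres disappear, as the achiral target requires.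

**Compound list**

1 | 4-allyl-2,6-dimethoxyphenol | C=CCc1cc(OC)c(O)c(OC)c1 | starting material
2 | (E)-2,6-dimethoxy-4-(prop-1-enyl)phenol | C/C=C/c1cc(OC)c(O)c(OC)c1 | intermediate
3 | (E)-isoeugenol, 2-methoxy-4-[(E)-prop-1-enyl]phenol | C/C=C/c1ccc(O)c(OC)c1 | starting material
4 | dienone quinone methide, 4-{2-[3-methoxy-2-oxo-5-((E)-prop-1-enyl)cyclohexa-3,5-dienyl]propylidene}-2,6-dimethoxycyclohexa-2,5-dienone (racemic, one enantiomer at the side-chain carbon drawn, ring sp3 carbon undefined) | C[C@H](C1C=C(/C=C/C)C=C(OC)C1=O)C=C1C=C(OC)C(=O)C(OC)=C1 | intermediate (not isolated)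
5 | phenol quinone methide, 4-{2-[2-hydroxy-3-methoxy-5-((E)-prop-1-enyl)phenyl]propylidene}-2,6-dimethoxycyclohexa-2,5-dienone (racemic, one enantiomer drawn) | C[C@H](c1cc(/C=C/C)cc(OC)c1O)C=C1C=C(OC)C(=O)C(OC)=C1 | intermediate (not isolated)
6 | rac-(2R,3R)-4-[7-methoxy-3-methyl-5-((E)-prop-1-enyl)-2,3-dihydrobenzofuran-2-yl]-2,6-dimethoxyphenol (trans) | C[C@H]1[C@H](c2cc(OC)c(O)c(OC)c2)Oc2c(OC)cc(/C=C/C)cc21 | intermediate
7 | rac-(2R,3R)-7-methoxy-3-methyl-5-[(E)-prop-1-enyl]-2-(3,4,5-trimethoxyphenyl)-2,3-dihydrobenzofuran (trans) | C[C@H]1[C@H](c2cc(OC)c(OC)c(OC)c2)Oc2c(OC)cc(/C=C/C)cc21 | intermediate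
8 | 1-[rac-(2R,3R)-7-methoxy-3-methyl-2-(3,4,5-trimethoxyphenyl)-2,3-dihydrobenzofuran-5-yl]propane-1,2-diol (syn glycol, both glycol diastereomers expected, one drawn) | C[C@H]1[C@H](c2cc(OC)c(OC)c(OC)c2)Oc2c(OC)cc([C@@H](O)[C@@H](C)O)cc21 | intermediate (not isolated)
9 | rac-(2R,3R)-7-methoxy-3-methyl-2-(3,4,5-trimethoxyphenyl)-2,3-dihydrobenzofuran-5-carbaldehyde (trans) | C[C@H]1[C@H](c2cc(OC)c(OC)c(OC)c2)Oc2c(OC)cc(C=O)cc21 | intermediate
10 | ocophyllal B, 7-methoxy-3-methyl-2-(3,4,5-trimethoxyphenyl)benzofuran-5-carbaldehyde | COc1cc(-c2oc3c(OC)cc(C=O)cc3c2C)cc(OC)c1OC | target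

**Step count and risks**

Total step count: 5. Longest linear sequence: 5 steps (1 → 2 → 6 → 7 → 9 → 10); 3 is bought and enters at step 2.

Steps most likely to fail:

Step 2 (key step). The radical pairing is not partner-selective: homo-coupling of 3, oxygen- and C8–C8'-bonding of the syringyl radical and further oxidation of the product phenol may leave the cross-coupled 6 as a minor component that is hard to purify. The fallback makes the same two ring-B bonds by a polar, palladium-mediated oxyarylation (Heck type), in which a C–I bond fixes the partner selectivity. It sets out from compound 2: O-methylation (MeI, K2CO3, acetone, reflux) should give (E)-isoelemicin F1. F1 and commercial 5-iodovanillin (4-hydroxy-3-iodo-5-methoxybenzaldehyde, COc1cc(C=O)cc(I)c1O) are then heated with Pd(OAc)2 (10 mol %) and Ag2CO3 (2 equiv) in acetone at 60 °C. Zerovalent palladium inserts into the C–I bond, the cationic arylpalladium species adds across the propenyl double bond with the aryl carbon going to the methyl-bearing carbon (C3–C3a), and the phenol oxygen then bonds to the benzylic carbon (O1–C2). This is the known way to trans-2-aryl-3-methyl-2,3-dihydrobenzofurans from o-iodophenols and propenylbenzenes. The product is the dihydrobenzofuran aldehyde, compound 9, where the fallback comes back to the route with only step 5 left.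

Step 5. Hydride abstraction at C2 may be slow because the formyl group para to O1 draws electron density from that oxygen, and forcing the reaction invites oxidation at the C3 methyl group or decomposition. The fallback changes the order of events, so that ring B is aromatised while ring A still carries the electron-releasing propenyl group. It sets out from compound 7: DDQ (1.2 equiv, 1,4-dioxane, 80 °C) should give 7-methoxy-3-methyl-5-[(E)-prop-1-enyl]-2-(3,4,5-trimethoxyphenyl)benzofuran F2. OsO4 (cat.), NaIO4 and 2,6-lutidine in dioxane/H2O should then cleave the disubstituted styrenyl double bond, through rac-(1R,2R)-1-[7-methoxy-3-methyl-2-(3,4,5-trimethoxyphenyl)benzofuran-5-yl]propane-1,2-diol F3 (not isolated), faster than they touch the tetrasubstituted aromatic C2=C3 bond. The fallback comes back to the route at compound 10.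

Step 4. In the one-pot osmium/periodate system the oxidation may run past the aldehyde (ketol or carboxylic acid) or stall at the glycol, and the two failures cannot be corrected independently. The fallback splits the transformation into two separately controlled reactions with an anhydrous cleaving agent. It sets out from compound 7: Upjohn dihydroxylation (OsO4 cat., NMO, acetone/H2O, rt) should give glycol 8, now isolated and purified. Criegee cleavage with Pb(OAc)4 in CH2Cl2 at 0 °C should then give compound 9, where the fallback comes back to the route.

**Further compounds**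

F1 | step 2 | (E)-isoelemicin, 1,2,3-trimethoxy-5-[(E)-prop-1-enyl]benzene | C/C=C/c1cc(OC)c(OC)c(OC)c1
F2 | step 5 | 7-methoxy-3-methyl-5-[(E)-prop-1-enyl]-2-(3,4,5-trimethoxyphenyl)benzofuran | C/C=C/c1cc(OC)c2oc(-c3cc(OC)c(OC)c(OC)c3)c(C)c2c1
F3 | step 5 | rac-(1R,2R)-1-[7-methoxy-3-methyl-2-(3,4,5-trimethoxyphenyl)benzofuran-5-yl]propane-1,2-diol | COc1cc(-c2oc3c(OC)cc([C@@H](O)[C@@H](C)O)cc3c2C)cc(OC)c1OC
F0 | step 4 | none | none
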